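It is easy to watch the percentage of target fall as the charge rises and conclude that a bigger charge buys less. So keep two things apart: f, the target as a fraction of the charge, and the target in mM, which is f times the charge.

| setting | epsilon | theta | west | south-west | north-west | south | north |
|---|---|---|---|---|---|---|---|
| substrate | 1.3 mM | 24 mM | 1.2 mM | 2.5 mM | 5.0 mM | 10 mM | 20 mM |
| gas phase | 0.78 mM (held) | 0.78 mM (held) | 0.78 mM (held) | 0.78 mM (held) | 0.78 mM (held) | 0.78 mM (held) | 0.78 mM (held) |
| remark | run made earlier | run made earlier |  |  |  |  |  |
| time |  |  | 80 min | 80 min | 80 min | 80 min | 80 min |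

| run | time / min | target / % | substrate / % |
|---|---|---|---|
| epsilon | 12.0 | 5.1 | 87.0 |
| epsilon | 25.0 | 10.2 | 73.3 |
| epsilon | 40.0 | 16.3 | 56.8 |
| epsilon | 50.0 | 16.8 | 52.1 |
| epsilon | 60.0 | 19.9 | 44.1 |
| epsilon | 80.0 | 25.1 | 34.0 |
| theta | 12.0 | 4.3 | 86.3 |
| theta | 25.0 | 8.2 | 74.0 |
| theta | 40.0 | 12.1 | 62.6 |
| theta | 50.0 | 13.1 | 54.1 |
| theta | 60.0 | 17.7 | 47.6 |
| theta | 80.0 | 17.7 | 37.0 |

(each reading ± 1 percentage point)

- a species is counted by the substrate in it: one homo dimer counts as two
- at the start none of the gas is dissolved
- the earlier runs were read with a standard deviation of 1 percentage point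
- candidate steps: gas phase <-> dissolved gas; substrate + dissolved gas -> target; substrate -> side product; 2 substrate -> homo dimer; target <-> isomer of the product
- "hardly changes" means that all values lie within two and a half points (for a concentration: within two and a half percent of the largest)

- [target] at the end for west, south-west, north-west, south, north, in this order
- how the row runs (rises all the way / rises, then falls / hardly changes / falls, then rises / falls all the way)

At 80.0 min, f reads 25.1% in epsilon and 17.7% in theta, so a first guess is that theta keeps 0.705 of epsilon's f. You should object: theta also reads 17.7% at 60.0 min, while its substrate goes from 47.6% to 37.0%, so scatter sits in that pair. Take the last 4 times together instead. The mean gap is 4.4 percentage points against a scatter of 1 point, and theta's summed target is 0.776 of epsilon's. Call the sag the fraction of f lost per mM of added charge: 0.00987 /mM. It is a small correction to epsilon's f, so compute only the correction.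

Is the sag lost substrate? Theta keeps 37.0% of its substrate and epsilon 34.0%, so theta keeps more. That is the pseudo-first-order pattern, and homo dimer does not show. But theta holds 4.25 mM of target, more than the saturation level of 0.78 mM, so gas must cross during the run. A heavier charge should therefore pull dissolved gas below saturation.

Is a straight-line sag fair? A reciprocal form through the same runs gives south 2.26 mM instead of 2.29 mM, so the form hardly matters here. The scatter on epsilon's f scales the row but leaves its shape alone.

My row is 0.301 mM, 0.620 mM, 1.21 mM, 2.29 mM, 4.09 mM. From south to north the charge is twice as large, while f keeps 0.892, so the row still climbs at its top.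

The forecast, holding that “gas supply begins to limit at high substrate”, gives 0.3 mM, 0.61 mM, 1.18 mM, 2.21 mM, 3.9 mM, rises all the way, ending lower than my north.

The flask gives 0.282 mM, 0.582 mM, 1.14 mM, 2.20 mM, 4.11 mM: rises all the way.

    gas phase ⇌ dissolved gas, rate k1*(csat - [dissolved gas]) (kL = 0.00797 /s)
    substrate + dissolved gas → target (k = 0.118 /M/s)
    substrate → side product (k = 1.33 × 10⁻⁴ /s)
    2 substrate → homo dimer (k = 1.25 × 10⁻⁵ /M/s)
    target ⇌ isomer of the product (K = 0.153, k = 7.31 × 10⁻⁵ /s)

North's 4.11 mM of target is held down by two things acting together, the hour of the reading and the step to side product: read at 800 min north gives 6.44 mM, and without that step 5.33 mM. A further part of north's shortfall is the drag of the crossing: with that drag removed, north gives 4.88 mM instead of 4.11 mM. That is a loss of 0.158, where the sag times north's charge gives 0.197. For south, the sag times the charge gives 0.0987, and at 40.0 min south's dissolved gas stands at 0.715 mM, short of saturation by a fraction 0.0837.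

The earlier runs and the new flask are simulated on assumed constants; the scatter is artificial.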